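In carotenoid numbering both end rings are the same 5-hydroxy-3-oxo ring with 6S configuration and differ only at C5. The route cuts each ring's β-ketol C3(=O)–C4H2–C5(OH)CH3: without C4 the ring is a cyclopentanone in which C6 is β to the C3 carbonyl, so C6 is set by asymmetric conjugate alkynylation. The key step puts C4 back: a fused cyclopropanol (bicyclo[3.1.0]hexan-1-ol) opens oxidatively at the C3–C5 bond, expanding the five- to the six-membered ring while O2 capture of the C5 radical creates ketone and tertiary alcohol together. The planar radical gives both C5 epimers, one per end group; C15 + C10 + C15 Wittig couplings finish.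

Key step: step 4

Remark: the SMILES is read as the all-E (5S,6S,5'R,6'S) isomer; compounds 1, 3 and 21 are taken as commercial; ring positions are quoted in carotenoid numbering (C1 = CMe2, C3 = C=O, C5 = C–OH, C6 = CH carrying the chain, C7–C11 = side chain).

Step 1
Reactants: 1 (2E)-3-methylpent-2-en-4-yn-1-ol
Product: 2 tert-butyldimethyl{[(2E)-3-methylpent-2-en-4-yn-1-yl]oxy}silane
Conditions: TBSCl, imidazole, DMF, 0 °C → rt
Reagents that add atoms: tert-butyldimethylsilyl chloride CC(C)(C)[Si](C)(C)Cl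
Why: Standard silyl ether protection of the primary alcohol, so that it neither quenches the alane nor directs the later Simmons–Smith reagent to the side-chain alkene.

Step 2
Reactants: 2 tert-butyldimethyl{[(2E)-3-methylpent-2-en-4-yn-1-yl]oxy}silane; 3 2,4,4-trimethylcyclopent-2-en-1-one
Product: 6 (3R)-3-[(3E)-5-(tert-butyldimethylsilyloxy)-3-methylpent-3-en-1-yn-1-yl]-2,4,4-trimethyl-1-(trimethylsilyloxy)cyclopent-1-ene (ring C3 = future C6), via alkynyldimethylalane 4 (not isolated), via aluminium enolate 5 (not isolated)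
Conditions: Me3Al, Et3N (10 mol %), PhMe, 60 °C; then 3, Ni(cod)2 (5 mol %), chiral bis(oxazoline) ligand (6 mol %, enantiomer chosen for the C6 sense shown), t-BuOMe, 0 °C; then TMSOTf, −20 → 0 °C
Reagents that add atoms: trimethylsilyl trifluoromethanesulfonate C[Si](C)(C)OS(=O)(=O)C(F)(F)F
Why: Nickel-catalysed conjugate addition of a dimethylaluminium acetylide to a cyclic enone, a known reaction also in its enantioselective bis(oxazoline) form, in which the chiral ligand selects the enone face and so sets C6, while O-silylation of the aluminium enolate fixes the C3=C5 enol ether regiochemistry.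

Step 3
Reactants: 6 the TMS enol ether of step 2
Product: 8 4-[(3E)-5-(tert-butyldimethylsilyloxy)-3-methylpent-3-en-1-yn-1-yl]-3,3,5-trimethylbicyclo[3.1.0]hexan-1-ol (cyclopropane CH2 anti to the alkynyl group), via siloxycyclopropane 7 (not isolated)
Conditions: Et2Zn, CH2I2, CH2Cl2, 0 °C; aqueous NH4Cl work-up; then K2CO3 (cat.), MeOH, 0 °C, short contact
Reagents that add atoms: diiodomethane ICI
Why: Furukawa-modified Simmons–Smith cyclopropanation, in which the zinc carbenoid attacks the electron-rich tetrasubstituted silyl enol ether much faster than the conjugated side-chain alkene or the alkyne and adds anti to the C6 substituent (two cyclopropane stereocentres that are erased again in step 4), followed by mild methanolysis of the trimethylsilyl ether, which frees the cyclopropanol without opening it.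

Step 4
Reactants: 8 the cyclopropanol of step 3
Product: 10 (3S,4R)-4-[(3E)-5-(tert-butyldimethylsilyloxy)-3-methylpent-3-en-1-yn-1-yl]-3-hydroxy-3,5,5-trimethylcyclohexan-1-one (trans-ketol: 5-OH trans to the C6 side chain), via trans-hydroperoxy ketone 9 (not isolated)
Conditions: Mn(acac)3 (5 mol %), O2 (1 atm), PhH, rt; then PPh3, 0 °C; chromatography (10 separated from 12)
Reagents that add atoms: dioxygen O=O
Why: Mn(III) oxidises the cyclopropanol O–H to a cyclopropyloxy radical whose β-scission breaks the internal C3–C5 bond and gives the ring-expanded tertiary C5 radical, which captures O2; the peroxyl radical is reduced to hydroperoxide 9 (in equilibrium with its bridged peroxy-hemiketal) and PPh3 reduces that to the β-ketol. The closest known reaction types are the Mn-catalysed aerobic opening of cyclopropanols to β-hydroperoxy ketones, the Fe(III)-mediated ring expansion of 1-siloxybicyclo[n.1.0]alkanes and the Dowd–Beckwith ring expansion, which runs through the same cyclopropyloxy radical. No ring is closed: the six-membered ring C1–C6 arises by one-carbon expansion of the cyclopentane C1–C2–C3–C5–C6, the Simmons–Smith carbon becoming C4 between C3 and C5. C6 is untouched, and C5 is formed from a planar radical, so both cyclopropane diastereomers of 8 would converge; its two faces are shielded to a similar extent (C6 alkynyl group on one, axial C1 methyl on the other), so both C5 epimers are expected and are separated, 10 here and 12 in step 5. The step needs scission of the endo bond rather than the exo C3–C4 bond, secured by strain release and the tertiary radical (an exo-opened primary radical can re-close to the same cyclopropyloxy radical), and a peroxyl radical that leaves the side chain alone, secured by having an alkyne (slow 5-exo-dig addition) and not an alkene next to C6.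

Step 5
Reactants: 8 the cyclopropanol of step 3
Product: 12 (3R,4R)-4-[(3E)-5-(tert-butyldimethylsilyloxy)-3-methylpent-3-en-1-yn-1-yl]-3-hydroxy-3,5,5-trimethylcyclohexan-1-one (cis-ketol: 5-OH cis to the C6 side chain), via cis-hydroperoxy ketone 11 (not isolated)
Conditions: same run as step 4 (Mn(acac)3, O2, PhH; PPh3); second diastereomer from the chromatography
Reagents that add atoms: dioxygen O=O
Why: Same oxidative cyclopropanol ring expansion as step 4, in which O2 capture of the planar C5 radical on the face syn to the alkynyl group gives the C5 epimer that supplies the second end group.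

Step 6
Reactants: 10 trans-ketol
Product: 13 (2E)-5-[(1R,2S)-2-hydroxy-4,4-dimethoxy-2,6,6-trimethylcyclohexyl]-3-methylpent-2-en-4-yn-1-ol
Conditions: HC(OMe)3, MeOH, CSA (cat.), rt
Reagents that add atoms: trimethyl orthoformate COC(OC)OC
Why: Acid-catalysed ketalisation masks the C3 ketone (and so the β-ketol) against the fluoride and alkoxide bases used later, and the same acidic methanol cleaves the primary TBS ether, while the non-allylic tertiary C5 alcohol should survive these mild anhydrous conditions.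

Step 7
Reactants: 13 ring-1 enynol ketal
Product: 15 (2E,4E)-5-[(1S,2S)-2-hydroxy-4,4-dimethoxy-2,6,6-trimethylcyclohexyl]-3-methylpenta-2,4-dien-1-ol, via ring-1 dienylsilane 14 (not isolated)
Conditions: [Cp*Ru(MeCN)3]PF6 (5 mol %), (EtO)3SiH, CH2Cl2, 0 °C → rt; then CuI (cat.), TBAF, THF, rt
Reagents that add atoms: none
Why: Ruthenium-catalysed trans-hydrosilylation of the internal alkyne followed by copper/fluoride protodesilylation with retention is a known net E-selective semi-reduction that needs no propargylic hydroxyl, tolerates the conjugated alkene, the free alcohols and the ketal, and converges from either silane regioisomer (Si at C8, as drawn, or at C7) on the 7E alkene, whereas an aluminium hydride would reduce this 2-en-4-yn-1-ol to an allene.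

Step 8
Reactants: 15 ring-1 dienol
Product: 16 {(2E,4E)-5-[(1S,2S)-2-hydroxy-4,4-dimethoxy-2,6,6-trimethylcyclohexyl]-3-methylpenta-2,4-dien-1-yl}triphenylphosphonium bromide
Conditions: PPh3·HBr, MeOH, rt
Reagents that add atoms: triphenylphosphine hydrobromide Br.c1ccc(cc1)P(c1ccccc1)c1ccccc1
Why: Classical C15 phosphonium salt formation, in which the acid ionises the primary dienyl alcohol and triphenylphosphine captures the pentadienyl cation at its unhindered C11 terminus, the dimethyl ketal being degenerate in methanol.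

Step 9
Reactants: 12 cis-ketol
Product: 17 (2E)-5-[(1R,2R)-2-hydroxy-4,4-dimethoxy-2,6,6-trimethylcyclohexyl]-3-methylpent-2-en-4-yn-1-ol
Conditions: HC(OMe)3, MeOH, CSA (cat.), rt
Reagents that add atoms: trimethyl orthoformate COC(OC)OC
Why: Same ketalisation with concurrent TBS cleavage as in step 6, applied to the C5 epimer.

Step 10
Reactants: 17 ring-2 enynol ketal
Product: 19 (2E,4E)-5-[(1S,2R)-2-hydroxy-4,4-dimethoxy-2,6,6-trimethylcyclohexyl]-3-methylpenta-2,4-dien-1-ol, via ring-2 dienylsilane 18 (not isolated)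
Conditions: [Cp*Ru(MeCN)3]PF6 (5 mol %), (EtO)3SiH, CH2Cl2, 0 °C → rt; then CuI (cat.), TBAF, THF, rt
Reagents that add atoms: none
Why: Same ruthenium-catalysed trans-hydrosilylation and protodesilylation as in step 7, giving the 7E,9E dienol of the second end group.

Step 11
Reactants: 19 ring-2 dienol
Product: 20 {(2E,4E)-5-[(1S,2R)-2-hydroxy-4,4-dimethoxy-2,6,6-trimethylcyclohexyl]-3-methylpenta-2,4-dien-1-yl}triphenylphosphonium bromide
Conditions: PPh3·HBr, MeOH, rt
Reagents that add atoms: triphenylphosphine hydrobromide Br.c1ccc(cc1)P(c1ccccc1)c1ccccc1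
Why: Same C15 phosphonium salt formation as in step 8.

Step 12
Reactants: 16 ring-1 C15 phosphonium bromide; 21 (2E,4E,6E)-2,7-dimethylocta-2,4,6-trienedial (3 equiv)
Product: 22 (2E,4E,6E,8E,10E,12E)-13-[(1S,2S)-2-hydroxy-4,4-dimethoxy-2,6,6-trimethylcyclohexyl]-2,7,11-trimethyltrideca-2,4,6,8,10,12-hexaenal (C25 apo-aldehyde)
Conditions: NaOMe, MeOH–CH2Cl2, 0 °C → rt; then heptane, 80 °C (Z → E)
Reagents that add atoms: none
Why: Wittig olefination of one formyl group of the C10 dialdehyde (used in excess to suppress double condensation) by the semi-stabilised C15 ylide forms C11=C12, and the 11Z isomer is equilibrated thermally to the all-E aldehyde.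

Step 13
Reactants: 20 ring-2 C15 phosphonium bromide; 22 C25 apo-aldehyde
Product: 23 all-E (5S,6S,5'R,6'S)-5,5'-dihydroxy-5,6,5',6'-tetrahydro-β,β-carotene-3,3'-dione bis(dimethyl ketal)
Conditions: NaOMe, MeOH–CH2Cl2, 0 °C → rt; then heptane, 80 °C (Z → E)
Reagents that add atoms: none
Why: The second Wittig olefination forms C11'=C12' and completes the C40 polyene, with thermal equilibration to the all-E isomer, the ketals and tertiary alcohols being inert to methoxide.

Step 14
Reactants: 23 C40 bis(dimethyl ketal)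
Product: 24 all-E (5S,6S,5'R,6'S)-5,5'-dihydroxy-5,6,5',6'-tetrahydro-β,β-carotene-3,3'-dione (target)
Conditions: PPTS (cat.), acetone–H2O (10:1), rt, dark, argon
Reagents that add atoms: water O
Why: Mild acid hydrolysis of the two dimethyl ketals releases both C3 ketones under conditions too weak to eliminate the tertiary β-hydroxyl groups or to isomerise the polyene.

Compound list
1 | (2E)-3-methylpent-2-en-4-yn-1-ol | C#C/C(C)=C/CO | starting material
2 | tert-butyldimethyl{[(2E)-3-methylpent-2-en-4-yn-1-yl]oxy}silane | C#C/C(C)=C/CO[Si](C)(C)C(C)(C)C | intermediate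
3 | 2,4,4-trimethylcyclopent-2-en-1-one | CC1=CC(C)(C)CC1=O | starting material
4 | [(3E)-5-(tert-butyldimethylsilyloxy)-3-methylpent-3-en-1-yn-1-yl]dimethylalane | C[Al](C)C#C/C(C)=C/CO[Si](C)(C)C(C)(C)C | intermediate
5 | dimethylaluminium enolate of the conjugate adduct (C6 as in the target) | CC(C)(C)[Si](C)(C)OC/C=C(C)/C#C[C@H]1C(C)(C)CC(O[Al](C)C)=C1C | intermediate
6 | (3R)-3-[(3E)-5-(tert-butyldimethylsilyloxy)-3-methylpent-3-en-1-yn-1-yl]-2,4,4-trimethyl-1-(trimethylsilyloxy)cyclopent-1-ene | CC(C)(C)[Si](C)(C)OC/C=C(C)/C#C[C@H]1C(C)(C)CC(O[Si](C)(C)C)=C1C | intermediate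
7 | 4-[(3E)-5-(tert-butyldimethylsilyloxy)-3-methylpent-3-en-1-yn-1-yl]-3,3,5-trimethyl-1-(trimethylsilyloxy)bicyclo[3.1.0]hexane, CH2 anti to the alkynyl group | CC(C)(C)[Si](C)(C)OC/C=C(C)/C#C[C@H]1C(C)(C)C[C@]2(O[Si](C)(C)C)C[C@]12C | intermediate
8 | 4-[(3E)-5-(tert-butyldimethylsilyloxy)-3-methylpent-3-en-1-yn-1-yl]-3,3,5-trimethylbicyclo[3.1.0]hexan-1-ol, CH2 anti to the alkynyl group | CC(C)(C)[Si](C)(C)OC/C=C(C)/C#C[C@H]1C(C)(C)C[C@]2(O)C[C@]12C | intermediate
9 | (3S,4R)-4-[(3E)-5-(tert-butyldimethylsilyloxy)-3-methylpent-3-en-1-yn-1-yl]-3-hydroperoxy-3,5,5-trimethylcyclohexan-1-one (OOH trans to the side chain) | CC(C)(C)[Si](C)(C)OC/C=C(C)/C#C[C@H]1C(C)(C)CC(=O)C[C@]1(C)OO | intermediate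
10 | (3S,4R)-4-[(3E)-5-(tert-butyldimethylsilyloxy)-3-methylpent-3-en-1-yn-1-yl]-3-hydroxy-3,5,5-trimethylcyclohexan-1-one (trans-ketol) | CC(C)(C)[Si](C)(C)OC/C=C(C)/C#C[C@H]1C(C)(C)CC(=O)C[C@]1(C)O | intermediate
11 | (3R,4R)-4-[(3E)-5-(tert-butyldimethylsilyloxy)-3-methylpent-3-en-1-yn-1-yl]-3-hydroperoxy-3,5,5-trimethylcyclohexan-1-one (OOH cis to the side chain) | CC(C)(C)[Si](C)(C)OC/C=C(C)/C#C[C@H]1C(C)(C)CC(=O)C[C@@]1(C)OO | intermediate
12 | (3R,4R)-4-[(3E)-5-(tert-butyldimethylsilyloxy)-3-methylpent-3-en-1-yn-1-yl]-3-hydroxy-3,5,5-trimethylcyclohexan-1-one (cis-ketol) | CC(C)(C)[Si](C)(C)OC/C=C(C)/C#C[C@H]1C(C)(C)CC(=O)C[C@@]1(C)O | intermediate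
13 | (2E)-5-[(1R,2S)-2-hydroxy-4,4-dimethoxy-2,6,6-trimethylcyclohexyl]-3-methylpent-2-en-4-yn-1-ol | OC/C=C(C)/C#C[C@H]1C(C)(C)CC(OC)(OC)C[C@]1(C)O | intermediate
14 | (2E,4Z)-5-[(1S,2S)-2-hydroxy-4,4-dimethoxy-2,6,6-trimethylcyclohexyl]-3-methyl-4-(triethoxysilyl)penta-2,4-dien-1-ol | OC/C=C(C)/C([Si](OCC)(OCC)OCC)=C/[C@H]1C(C)(C)CC(OC)(OC)C[C@]1(C)O | intermediate
15 | (2E,4E)-5-[(1S,2S)-2-hydroxy-4,4-dimethoxy-2,6,6-trimethylcyclohexyl]-3-methylpenta-2,4-dien-1-ol | OC/C=C(C)/C=C/[C@H]1C(C)(C)CC(OC)(OC)C[C@]1(C)O | intermediate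
16 | {(2E,4E)-5-[(1S,2S)-2-hydroxy-4,4-dimethoxy-2,6,6-trimethylcyclohexyl]-3-methylpenta-2,4-dien-1-yl}triphenylphosphonium bromide | [Br-].c1ccccc1[P+](c1ccccc1)(c1ccccc1)C/C=C(C)/C=C/[C@H]1C(C)(C)CC(OC)(OC)C[C@]1(C)O | intermediate
17 | (2E)-5-[(1R,2R)-2-hydroxy-4,4-dimethoxy-2,6,6-trimethylcyclohexyl]-3-methylpent-2-en-4-yn-1-ol | OC/C=C(C)/C#C[C@H]1C(C)(C)CC(OC)(OC)C[C@@]1(C)O | intermediate
18 | (2E,4Z)-5-[(1S,2R)-2-hydroxy-4,4-dimethoxy-2,6,6-trimethylcyclohexyl]-3-methyl-4-(triethoxysilyl)penta-2,4-dien-1-ol | OC/C=C(C)/C([Si](OCC)(OCC)OCC)=C/[C@H]1C(C)(C)CC(OC)(OC)C[C@@]1(C)O | intermediate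
19 | (2E,4E)-5-[(1S,2R)-2-hydroxy-4,4-dimethoxy-2,6,6-trimethylcyclohexyl]-3-methylpenta-2,4-dien-1-ol | OC/C=C(C)/C=C/[C@H]1C(C)(C)CC(OC)(OC)C[C@@]1(C)O | intermediate
20 | {(2E,4E)-5-[(1S,2R)-2-hydroxy-4,4-dimethoxy-2,6,6-trimethylcyclohexyl]-3-methylpenta-2,4-dien-1-yl}triphenylphosphonium bromide | [Br-].c1ccccc1[P+](c1ccccc1)(c1ccccc1)C/C=C(C)/C=C/[C@H]1C(C)(C)CC(OC)(OC)C[C@@]1(C)O | intermediate
21 | (2E,4E,6E)-2,7-dimethylocta-2,4,6-trienedial | O=C/C(C)=C/C=C/C=C(C)/C=O | starting material
22 | (2E,4E,6E,8E,10E,12E)-13-[(1S,2S)-2-hydroxy-4,4-dimethoxy-2,6,6-trimethylcyclohexyl]-2,7,11-trimethyltrideca-2,4,6,8,10,12-hexaenal | O=C/C(C)=C/C=C/C=C(C)/C=C/C=C(C)/C=C/[C@H]1C(C)(C)CC(OC)(OC)C[C@]1(C)O | intermediate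
23 | all-E (5S,6S,5'R,6'S)-5,5'-dihydroxy-5,6,5',6'-tetrahydro-β,β-carotene-3,3'-dione bis(dimethyl ketal) | CC(/C=C/C=C(C)/C=C/[C@H]1C(C)(C)CC(OC)(OC)C[C@]1(C)O)=C\C=C\C=C(C)\C=C\C=C(C)\C=C\[C@H]1C(C)(C)CC(OC)(OC)C[C@@]1(C)O | intermediate
24 | all-E (5S,6S,5'R,6'S)-5,5'-dihydroxy-5,6,5',6'-tetrahydro-β,β-carotene-3,3'-dione | CC(/C=C/C=C(C)/C=C/[C@H]1C(C)(C)CC(=O)C[C@]1(C)O)=C\C=C\C=C(C)\C=C\C=C(C)\C=C\[C@H]1C(C)(C)CC(=O)C[C@@]1(C)O | target

Total step count: 14 numbered steps; steps 4 and 5 are the two isolated products of one oxidation run, so there are 13 separate operations.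
Longest linear sequence: 10 steps (1, 2, 3, 4, 6, 7, 8, 12, 13, 14).

Steps most likely to fail

Step 4 (and its twin, step 5). Oxygen capture at the C5 radical may be strongly one-sided, leaving one epimer in short supply, and exo-bond scission or addition of the peroxyl radical to the side chain may erode the yield. The fallback sets out from 7 (the crude siloxycyclopropane of step 3, taken before the methanolysis) and comes back at 10 and at 12. Fe(III)-mediated ring expansion of 7 (FeCl3, DMF, 0 °C) should give the ring-expanded β-chloro ketone F1, and NaOAc in MeOH eliminates HCl to the cyclohexenone F2. For 10, nucleophilic epoxidation of F2 (H2O2, NaOH, MeOH, −10 °C) anti to the alkynyl group should give the epoxy ketone F3, and reductive opening of this α,β-epoxy ketone (SmI2, THF–MeOH, −90 °C) gives 10. For 12, Luche reduction of F2 gives the cis allylic alcohol F4, with the hydroxyl on the side-chain face, together with the trans allylic alcohol F5, which is separated and returned to F2 with MnO2. VO(acac)2/t-BuOOH epoxidation of F4, directed by the hydroxyl, gives the epoxy alcohol F6; Red-Al delivers hydride to C4 to give the 1,3-diol F7; selective oxidation of the secondary alcohol (TEMPO, PhI(OAc)2) gives 12.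

Step 2. The alkynyl transfer may stall or lose facial control on this α-methyl, γ,γ-dimethyl enone, and O-silylation of the aluminium enolate may be incomplete. The fallback sets out from 3 and comes back at 6. The zinc acetylide of 2 (n-BuLi, then ZnBr2) is added to 3 under TMSOTf promotion without a chiral catalyst, which should give the racemic silyl enol ether F8. Methanolysis (K2CO3, MeOH), which also equilibrates C2, gives the racemic 2,3-trans ketone F9. Preparative chromatography on a chiral stationary phase gives the enantiomer with the required C6 configuration, the resolved trans ketone F10. Thermodynamic O-silylation of F10 (TMSOTf, Et3N, CH2Cl2, rt) returns 6.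

Step 7 (and its twin, step 10). Hydrosilylation at the hindered C7≡C8 bond may be slow, the free hydroxyl groups may be silylated, or protodesilylation of the dienylsilane may be incomplete. The fallback sets out from 13 and 17 and comes back at 16 and 20. Zn(Cu/Ag) in MeOH–H2O reduces the conjugated triple bond to the cis alkene, giving the ring-1 7Z dienol F11 from 13 and the ring-2 7Z dienol F12 from 17. Treatment of each with PPh3·HBr in MeOH at 40 °C ionises the dienol to the pentadienyl cation, in which the strained 7Z bond should relax to 7E before triphenylphosphine captures C11. This returns 16 from F11 and 20 from F12.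

Further compounds
F1 | step 4 | 4-[(3E)-5-(tert-butyldimethylsilyloxy)-3-methylpent-3-en-1-yn-1-yl]-3-chloro-3,5,5-trimethylcyclohexan-1-one (C3 epimers) | CC(C)(C)[Si](C)(C)OC/C=C(C)/C#C[C@H]1C(C)(C)CC(=O)CC1(C)Cl
F2 | step 4 | 4-[(3E)-5-(tert-butyldimethylsilyloxy)-3-methylpent-3-en-1-yn-1-yl]-3,5,5-trimethylcyclohex-2-en-1-one (C4 as C6 of the target) | CC(C)(C)[Si](C)(C)OC/C=C(C)/C#C[C@H]1C(C)(C)CC(=O)C=C1C
F3 | step 4 | 2,3-epoxy-4-[(3E)-5-(tert-butyldimethylsilyloxy)-3-methylpent-3-en-1-yn-1-yl]-3,5,5-trimethylcyclohexan-1-one, epoxide trans to the side chain | CC(C)(C)[Si](C)(C)OC/C=C(C)/C#C[C@H]1C(C)(C)CC(=O)[C@@H]2O[C@]12C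
F4 | step 4 | 4-[(3E)-5-(tert-butyldimethylsilyloxy)-3-methylpent-3-en-1-yn-1-yl]-3,5,5-trimethylcyclohex-2-en-1-ol, OH cis to the side chain | CC(C)(C)[Si](C)(C)OC/C=C(C)/C#C[C@H]1C(C)(C)C[C@@H](O)C=C1C
F5 | step 4 | 4-[(3E)-5-(tert-butyldimethylsilyloxy)-3-methylpent-3-en-1-yn-1-yl]-3,5,5-trimethylcyclohex-2-en-1-ol, OH trans to the side chain | CC(C)(C)[Si](C)(C)OC/C=C(C)/C#C[C@H]1C(C)(C)C[C@H](O)C=C1C
F6 | step 4 | 2,3-epoxy-4-[(3E)-5-(tert-butyldimethylsilyloxy)-3-methylpent-3-en-1-yn-1-yl]-3,5,5-trimethylcyclohexan-1-ol, epoxide and OH cis to the side chain | CC(C)(C)[Si](C)(C)OC/C=C(C)/C#C[C@H]1C(C)(C)C[C@@H](O)[C@H]2O[C@@]12C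
F7 | step 4 | 4-[(3E)-5-(tert-butyldimethylsilyloxy)-3-methylpent-3-en-1-yn-1-yl]-3,5,5-trimethylcyclohexane-1,3-diol, both OH cis to the side chain | CC(C)(C)[Si](C)(C)OC/C=C(C)/C#C[C@H]1C(C)(C)C[C@@H](O)C[C@@]1(C)O
F8 | step 2 | racemic 3-[(3E)-5-(tert-butyldimethylsilyloxy)-3-methylpent-3-en-1-yn-1-yl]-2,4,4-trimethyl-1-(trimethylsilyloxy)cyclopent-1-ene | CC(C)(C)[Si](C)(C)OC/C=C(C)/C#CC1C(C)(C)CC(O[Si](C)(C)C)=C1C
F9 | step 2 | racemic 2,3-trans-3-[(3E)-5-(tert-butyldimethylsilyloxy)-3-methylpent-3-en-1-yn-1-yl]-2,4,4-trimethylcyclopentan-1-one | CC(C)(C)[Si](C)(C)OC/C=C(C)/C#CC1C(C)(C)CC(=O)C1C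
F10 | step 2 | 2,3-trans-3-[(3E)-5-(tert-butyldimethylsilyloxy)-3-methylpent-3-en-1-yn-1-yl]-2,4,4-trimethylcyclopentan-1-one, single enantiomer (C3 as C6 of the target) | CC(C)(C)[Si](C)(C)OC/C=C(C)/C#C[C@H]1C(C)(C)CC(=O)[C@@H]1C
F11 | step 7 | (2E,4Z)-5-[(1S,2S)-2-hydroxy-4,4-dimethoxy-2,6,6-trimethylcyclohexyl]-3-methylpenta-2,4-dien-1-ol | OC/C=C(C)/C=C\[C@H]1C(C)(C)CC(OC)(OC)C[C@]1(C)O
F12 | step 7 | (2E,4Z)-5-[(1S,2R)-2-hydroxy-4,4-dimethoxy-2,6,6-trimethylcyclohexyl]-3-methylpenta-2,4-dien-1-ol | OC/C=C(C)/C=C\[C@H]1C(C)(C)CC(OC)(OC)C[C@@]1(C)O
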